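**Plan**
- Retrosynthesis: the C3′ tertiary alcohol is cut back to a methyl ketone (one C3′–CH3 bond). Then C1′–C2′ and C2′–O(ester) are cut together, giving 7-methoxycoumarin-6-carbaldehyde, diazoacetone and isovaleric acid.
- Enabling feature: C2′, the CH carrying the isovalerate, lies between the benzylic carbinol C1′ on coumarin C6 and the carbinol carbon C3′. As a carbene carbon it can take up the acid oxygen and the aldehyde carbon in one event.
- Forward: the pyranone ring of the coumarin is the only ring made, by Wittig–lactonisation of a bromosalicylaldehyde; the bromide is then turned into vinyl and formyl. Diazoacetone comes from acetylacetone. The three-component coupling joins the side chain; silylation, methyl addition and desilylation finish it.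
- Stereochemistry: both centres (1′R,2′S, syn) are set in the coupling by a chiral phosphoric acid. Later steps create no stereocentre and do not touch C1′ or C2′.

Key step: step 6

Assumption: the sense of induction of the chiral phosphoric acid in this new reaction cannot be assigned in advance; the (R) acid is written, and its (S) enantiomer would be used instead if the first trial shows that (R) leads to the (1S,2R) antipode.

**Route**

Step 1
Reactants: 1 5-bromo-2-hydroxy-4-methoxybenzaldehyde
Product: 4 6-bromo-7-methoxy-2H-chromen-2-one, via (E)-cinnamate ester 2 (not isolated), via (Z)-cinnamate ester 3 (not isolated)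
Conditions: Ph3P=CHCO2Et (1.2 equiv), N,N-diethylaniline, reflux (about 215 °C), N2
Reagents that add atoms: ethyl (triphenylphosphoranylidene)acetate, CCOC(=O)C=P(c1ccccc1)(c1ccccc1)c1ccccc1
Why: A Wittig olefination with the stabilised ylide gives cinnamate 2, which in refluxing N,N-diethylaniline equilibrates with its (Z) isomer 3, whose ortho phenol closes the pyranone by intramolecular transesterification with loss of ethanol (Wittig–lactonisation coumarin synthesis); the aryl bromide and the methyl ether are inert.

Step 2
Reactants: 4 6-bromo-7-methoxy-2H-chromen-2-one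
Product: 5 6-ethenyl-7-methoxy-2H-chromen-2-one
Conditions: CH2=CHSnBu3 (1.2 equiv), Pd(PPh3)4 (5 mol %), toluene, 100 °C
Reagents that add atoms: tributyl(vinyl)stannane, C=C[Sn](CCCC)(CCCC)CCCC
Why: Stille cross-coupling, in which oxidative addition of the electron-poor aryl bromide to zerovalent palladium, vinyl transfer from tin and reductive elimination proceed under neutral conditions that leave the lactone untouched.

Step 3
Reactants: 5 6-ethenyl-7-methoxy-2H-chromen-2-one
Product: 6 7-methoxy-2-oxo-2H-chromene-6-carbaldehyde
Conditions: OsO4 (2 mol %), NaIO4 (4 equiv), 2,6-lutidine (2 equiv), 1,4-dioxane/H2O (3:1), rt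
Reagents that add atoms: sodium periodate, [Na+].[O-][I](=O)(=O)=O (terminal source of the aldehyde oxygen, passed on through osmium tetroxide, O=[Os](=O)(=O)=O)
Why: Lemieux–Johnson oxidative cleavage, in which OsO4 dihydroxylates the styrene-type vinyl group far faster than the electron-poor conjugated C3=C4 bond of the pyranone, NaIO4 cleaves the diol to the aldehyde and formaldehyde and reoxidises osmium, and 2,6-lutidine suppresses over-oxidation.

Step 4
Reactants: 7 acetylacetone (pentane-2,4-dione)
Product: 8 3-diazopentane-2,4-dione
Conditions: 4-acetamidobenzenesulfonyl azide (1.05 equiv), Et3N (1.2 equiv), MeCN, 0 °C to rt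
Reagents that add atoms: 4-acetamidobenzenesulfonyl azide, CC(=O)Nc1ccc(cc1)S(=O)(=O)N=[N+]=[N-]
Why: Regitz diazo transfer, in which the triethylammonium enolate of the 1,3-diketone attacks the terminal nitrogen of the sulfonyl azide and the adduct collapses to the 2-diazo-1,3-diketone and the sulfonamide.

Step 5
Reactants: 8 3-diazopentane-2,4-dione
Product: 9 diazoacetone (1-diazopropan-2-one)
Conditions: aq NaOH (1 M, 1.5 equiv), Et2O, 0 °C to rt; extracted into CH2Cl2, dried and used as a titrated solution without concentration to dryness
Reagents that add atoms: none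
Why: Deacylative (retro-Claisen type) cleavage of a 2-diazo-1,3-diketone, in which hydroxide adds to one acetyl carbonyl and the tetrahedral intermediate expels the diazo-stabilised carbanion that is protonated to diazoacetone; the volatile, hazardous product is kept cold and in solution.

Step 6
Reactants: 6 7-methoxy-2-oxo-2H-chromene-6-carbaldehyde; 9 diazoacetone; 10 isovaleric acid (3-methylbutanoic acid)
Product: 12 (1R,2S)-1-hydroxy-1-(7-methoxy-2-oxo-2H-chromen-6-yl)-3-oxobutan-2-yl 3-methylbutanoate, via (Z)-enol 11 (not isolated)
Conditions: Rh2(OAc)4 (2 mol %), (R)-3,3′-bis(2,4,6-triisopropylphenyl)-1,1′-binaphthyl-2,2′-diyl hydrogen phosphate (10 mol %), 4 Å molecular sieves, CH2Cl2, −20 °C; 9 (2.0 equiv) added over 4 h by syringe pump to 6 (1.0 equiv) and 10 (1.5 equiv)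
Reagents that add atoms: none
Why: Proposed new method: Rh2(OAc)4, a divalent rhodium carboxylate, decomposes diazoacetone 9 to an electrophilic rhodium carbene that is captured by the O–H of acid 10 and, through the ylide-like adduct, releases the (Z)-enol 11 of isovaleryloxyacetone; the chiral phosphoric acid intercepts 11 before the 1,2-proton shift and delivers it to aldehyde 6 in a closed, doubly hydrogen-bonded transition state (P=O to the enol O–H, P–OH to the aldehyde oxygen), forming C2′–O and C1′–C2′ in one operation. The closest known reaction type is the three-component aldol-type trapping, by aldehydes, of oxonium ylides or enols generated from diazo carbonyl compounds and alcohols or water under Rh2(OAc)4 and chiral phosphoric acid co-catalysis; new here are a carboxylic acid as the O–H partner and a diazo methyl ketone as the carbene source. No ring is closed, so no mode of ring closure applies. The syn relationship of C1′ and C2′ should follow from the (Z) geometry of enol 11 in the chair-like assembly, and the absolute configuration (1R at C1′, 2S at C2′) is set by the binaphthyl pocket of the acid, which exposes one face of the bound aldehyde. The step needs chemoselectivity for aldol trapping over plain O–H insertion and over carbonyl-ylide formation; it is secured by the non-enolisable aldehyde with its ortho methoxy group as a second hydrogen-bond contact, by keeping 6 concentrated while 9 is added slowly, and by the carboxylic acid being a far better carbene trap than the aldehyde oxygen.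

Step 7
Reactants: 12 (1R,2S)-1-hydroxy-1-(7-methoxy-2-oxo-2H-chromen-6-yl)-3-oxobutan-2-yl 3-methylbutanoate
Product: 13 (1R,2S)-1-(7-methoxy-2-oxo-2H-chromen-6-yl)-3-oxo-1-[(triethylsilyl)oxy]butan-2-yl 3-methylbutanoate
Conditions: Et3SiOTf (1.2 equiv), 2,6-lutidine (2.0 equiv), CH2Cl2, −78 °C
Reagents that add atoms: triethylsilyl trifluoromethanesulfonate, CC[Si](CC)(CC)OS(=O)(=O)C(F)(F)F
Why: Silyl ether formation with a silyl triflate and a hindered pyridine base at −78 °C is faster than acyl migration or ketone enolisation, and it masks O1′ so that no alkoxide can form beside the ester in the next step; neither stereocentre is touched.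

Step 8
Reactants: 13 (1R,2S)-1-(7-methoxy-2-oxo-2H-chromen-6-yl)-3-oxo-1-[(triethylsilyl)oxy]butan-2-yl 3-methylbutanoate
Product: 14 (1R,2S)-3-hydroxy-1-(7-methoxy-2-oxo-2H-chromen-6-yl)-3-methyl-1-[(triethylsilyl)oxy]butan-2-yl 3-methylbutanoate
Conditions: MeLi (1.5 equiv), anhydrous CeCl3 (1.6 equiv), THF, −78 °C; AcOH quench at −78 °C
Reagents that add atoms: methyllithium, [Li]C (used as methylcerium dichloride, C[Ce](Cl)Cl, formed in the flask with CeCl3)
Why: Imamoto organocerium 1,2-addition, in which the oxophilic, weakly basic methylcerium reagent adds to the ketone much faster than it attacks the isovalerate or the lactone or removes the C2′ proton, the cold acetic acid quench protonates the tertiary alkoxide before it can take over the neighbouring acyl group, and no stereocentre is created because C3′ then carries two methyl groups.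

Step 9
Reactants: 14 (1R,2S)-3-hydroxy-1-(7-methoxy-2-oxo-2H-chromen-6-yl)-3-methyl-1-[(triethylsilyl)oxy]butan-2-yl 3-methylbutanoate
Product: 15 (1R,2S)-1,3-dihydroxy-1-(7-methoxy-2-oxo-2H-chromen-6-yl)-3-methylbutan-2-yl 3-methylbutanoate
Conditions: HF·pyridine, pyridine, THF, 0 °C
Reagents that add atoms: none
Why: Fluoride-mediated cleavage of the triethylsilyl ether with pyridine-buffered HF·pyridine is nearly neutral, so the ester should stay on O2′, the benzylic C1′–O bond should not ionise and the lactone should not open.

**Compound list**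

1 | 5-bromo-2-hydroxy-4-methoxybenzaldehyde | COc1cc(O)c(C=O)cc1Br | starting material
2 | ethyl (E)-3-(5-bromo-2-hydroxy-4-methoxyphenyl)prop-2-enoate (formed in the flask, not isolated) | CCOC(=O)/C=C/c1cc(Br)c(OC)cc1O | intermediate
3 | ethyl (Z)-3-(5-bromo-2-hydroxy-4-methoxyphenyl)prop-2-enoate (formed in the flask, not isolated) | CCOC(=O)/C=C\c1cc(Br)c(OC)cc1O | intermediate
4 | 6-bromo-7-methoxy-2H-chromen-2-one | COc1cc2oc(=O)ccc2cc1Br | intermediate
5 | 6-ethenyl-7-methoxy-2H-chromen-2-one | COc1cc2oc(=O)ccc2cc1C=C | intermediate
6 | 7-methoxy-2-oxo-2H-chromene-6-carbaldehyde | COc1cc2oc(=O)ccc2cc1C=O | intermediate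
7 | acetylacetone (pentane-2,4-dione) | CC(=O)CC(C)=O | starting material
8 | 3-diazopentane-2,4-dione | CC(=O)C(=[N+]=[N-])C(C)=O | intermediate
9 | diazoacetone (1-diazopropan-2-one) | CC(=O)C=[N+]=[N-] | intermediate
10 | isovaleric acid (3-methylbutanoic acid) | CC(C)CC(=O)O | starting material
11 | (Z)-2-hydroxyprop-1-en-1-yl 3-methylbutanoate (enol, formed in the flask, not isolated) | CC(C)CC(=O)O/C=C(\O)C | intermediate
12 | (1R,2S)-1-hydroxy-1-(7-methoxy-2-oxo-2H-chromen-6-yl)-3-oxobutan-2-yl 3-methylbutanoate | COc1cc2oc(=O)ccc2cc1[C@@H](O)[C@H](OC(=O)CC(C)C)C(C)=O | intermediate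
13 | (1R,2S)-1-(7-methoxy-2-oxo-2H-chromen-6-yl)-3-oxo-1-[(triethylsilyl)oxy]butan-2-yl 3-methylbutanoate | COc1cc2oc(=O)ccc2cc1[C@@H](O[Si](CC)(CC)CC)[C@H](OC(=O)CC(C)C)C(C)=O | intermediate
14 | (1R,2S)-3-hydroxy-1-(7-methoxy-2-oxo-2H-chromen-6-yl)-3-methyl-1-[(triethylsilyl)oxy]butan-2-yl 3-methylbutanoate | COc1cc2oc(=O)ccc2cc1[C@@H](O[Si](CC)(CC)CC)[C@H](OC(=O)CC(C)C)C(C)(C)O | intermediate
15 | (1R,2S)-1,3-dihydroxy-1-(7-methoxy-2-oxo-2H-chromen-6-yl)-3-methylbutan-2-yl 3-methylbutanoate (CNP0260807.1) | COc1cc2oc(=O)ccc2cc1[C@@H](O)[C@H](OC(=O)CC(C)C)C(C)(C)O | target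

**Step count**

Total: 9 steps. Longest linear sequence: 7 steps (steps 1, 2, 3, 6, 7, 8, 9 from compound 1); the diazoacetone branch (steps 4 and 5) joins at step 6.

**Steps most likely to fail**

Step 6 (new method). The enol may tautomerise to the plain O–H insertion product before the aldehyde traps it. Trapping through a carboxylic-acid-catalysed background pathway may also erode diastereo- and enantioselectivity. The fallback uses known chemistry, sets out from aldehyde 6 and returns at compound 13.
- A primary-amino-acid-catalysed syn-selective direct aldol of 6 with 1-[(4-methoxybenzyl)oxy]propan-2-one (O-tert-butyl-D-threonine, N-methylpyrrolidone, 4 °C) would proceed through the (Z)-enamine and should give (3S,4R)-4-hydroxy-4-(7-methoxy-2-oxo-2H-chromen-6-yl)-3-[(4-methoxybenzyl)oxy]butan-2-one F1. The D catalyst is the expected choice; the L catalyst would be used if the sense proves opposite.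
- Silylation (Et3SiOTf, 2,6-lutidine, CH2Cl2, −78 °C) would give (3S,4R)-4-(7-methoxy-2-oxo-2H-chromen-6-yl)-3-[(4-methoxybenzyl)oxy]-4-[(triethylsilyl)oxy]butan-2-one F2.
- Oxidative removal of the 4-methoxybenzyl ether (2,3-dichloro-5,6-dicyano-1,4-benzoquinone, CH2Cl2/pH 7 buffer, 0 °C) would free only O2′ and give (3S,4R)-3-hydroxy-4-(7-methoxy-2-oxo-2H-chromen-6-yl)-4-[(triethylsilyl)oxy]butan-2-one F3.
- Acylation with isovaleryl chloride (pyridine, catalytic 4-(dimethylamino)pyridine, CH2Cl2, −20 °C) would deliver 13. The two oxygens are told apart here by the order of protection, not by the coupling.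

Step 8. The new C3′ alkoxide may take over the acyl group from O2′. The organometallic may also attack the lactone or the isovalerate, or deprotonate C2′ with loss of the β-silyloxy group. The fallback sets out from 13 and returns at 14 without forming an alkoxide beside the ester.
- Non-basic Takai–Lombardo methylenation of the ketone (Zn, CH2Br2, TiCl4, THF/CH2Cl2, 0 °C to rt) would give (1R,2R)-1-(7-methoxy-2-oxo-2H-chromen-6-yl)-3-methyl-1-[(triethylsilyl)oxy]but-3-en-2-yl 3-methylbutanoate F4. The descriptor at C2′ changes only because the priorities change.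
- Mukaiyama Markovnikov hydration of the 1,1-disubstituted alkene (Co(acac)2 catalyst, PhSiH3, O2, THF/i-PrOH, rt) would give 14. The silane is limited so that the conjugated C3=C4 bond of the pyranone is left alone.

Step 9. Once O1′ is freed the isovalerate may migrate from O2′ to O1′ or O3′. The electron-rich benzylic C1′–O bond may also ionise under acidic fluoride. The fallback sets out from 12 and comes back at 15, so it avoids the silyl ether and its removal (steps 7 to 9).
- Aldol 12 would be treated directly with MeTi(OiPr)3 (3 equiv, from MeLi and ClTi(OiPr)3; CH2Cl2/THF, −40 to 0 °C).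
- The C1′ hydroxyl exchanges onto titanium and the methyl group is delivered intramolecularly to the neighbouring ketone. The reagent is non-basic and inert toward esters and the lactone.
- A cold aqueous NH4F quench would give 15. No new compound is made.

**Further compounds**

F1 | step 6 | (3S,4R)-4-hydroxy-4-(7-methoxy-2-oxo-2H-chromen-6-yl)-3-[(4-methoxybenzyl)oxy]butan-2-one | COc1cc2oc(=O)ccc2cc1[C@@H](O)[C@H](OCc1ccc(OC)cc1)C(C)=O
F2 | step 6 | (3S,4R)-4-(7-methoxy-2-oxo-2H-chromen-6-yl)-3-[(4-methoxybenzyl)oxy]-4-[(triethylsilyl)oxy]butan-2-one | COc1cc2oc(=O)ccc2cc1[C@@H](O[Si](CC)(CC)CC)[C@H](OCc1ccc(OC)cc1)C(C)=O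
F3 | step 6 | (3S,4R)-3-hydroxy-4-(7-methoxy-2-oxo-2H-chromen-6-yl)-4-[(triethylsilyl)oxy]butan-2-one | COc1cc2oc(=O)ccc2cc1[C@@H](O[Si](CC)(CC)CC)[C@H](O)C(C)=O
F4 | step 8 | (1R,2R)-1-(7-methoxy-2-oxo-2H-chromen-6-yl)-3-methyl-1-[(triethylsilyl)oxy]but-3-en-2-yl 3-methylbutanoate | COc1cc2oc(=O)ccc2cc1[C@@H](O[Si](CC)(CC)CC)[C@H](OC(=O)CC(C)C)C(C)=C
F0 | step 9 | none | none
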